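The ring atoms are numbered as in clerodanes: ring C1–C10, exocyclic methylene C19, ester C18. The ten-membered carbocycle is cut at C5–C6, the bond between the sp2 carbon that carries C19 and the saturated C6–C9 half. The key step hydroborates a terminal C6=C7 vinyl group. It then couples the resulting B-alkyl group with an allenylic ester under zerovalent palladium in an SN2′ sense. One operation closes the ring, converts the C19=C5=C4 allene into the C19=C5–C4=C3 diene and sets the C3=C4 geometry. It exploits the 2-alkyl-1,3-diene motif C19=C5(C6)–C4=C3 and the fold given by the cis C1=C2 bond and quaternary C9. The precursor is an acyclic α-(acyloxyalkyl)allenoate.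

Key step: step 13

Atom labels: C1=C2 (Z), C3=C4(C18O2Me), C5=C19H2, C6H2, C7H2, C8H(C17H3), C9(C20H3)(C11H2–C12H(O-acyl)-furan-3-yl), C10H2. Each atom keeps its label in all precursors.

Assumption: the acyl stereocentre of the target corresponds to (R)-2-methylbutanoic acid, taken as a purchasable single enantiomer. The C3 carbinol centre of 19, 21 and 22 is carried as a mixture of epimers because it becomes sp2 in step 13.

Step 1
Reactants: 1 furan-3-carbaldehyde; 2 tributyl(2-methylprop-2-en-1-yl)stannane
Product: 3 (1R)-1-(furan-3-yl)-3-methylbut-3-en-1-ol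
Conditions: (R)-BINOL (20 mol%), Ti(OiPr)4 (10 mol%), 4 Å MS, CH2Cl2, −20 °C; aq. NaHCO3
Reagents that add atoms: tributyl(2-methylprop-2-en-1-yl)stannane (2), C=C(C)C[Sn](CCCC)(CCCC)CCCC
Why: Keck asymmetric allylation, in which the (R)-BINOL–titanium Lewis acid shields one aldehyde face so that the methallylstannane should give the (R)-carbinol that becomes C12.

Step 2
Reactants: 3; 4 prop-2-enoyl chloride
Product: 5 (1R)-1-(furan-3-yl)-3-methylbut-3-en-1-yl prop-2-enoate
Conditions: Et3N, DMAP (cat.), CH2Cl2, 0 °C
Reagents that add atoms: prop-2-enoyl chloride (4), C=CC(=O)Cl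
Why: O-acylation of a secondary alcohol with an acid chloride, which does not touch C12.

Step 3
Reactants: 5
Product: 6 (6R)-6-(furan-3-yl)-4-methyl-5,6-dihydro-2H-pyran-2-one
Conditions: second-generation Grubbs catalyst (5 mol%), CH2Cl2 (0.01 M), reflux
Reagents that add atoms: none
Why: Ring-closing metathesis of an acrylate with a 1,1-disubstituted alkene, an established entry to 4-methyl-5,6-dihydropyran-2-ones that is driven by loss of ethene.

Step 4
Reactants: 6; 7 allylmagnesium bromide
Product: 9 (4S,6R)-4-allyl-6-(furan-3-yl)-4-methyloxan-2-one, via trimethylsilyl ketene acetal 8 (not isolated)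
Conditions: 7 (2 equiv), CuI (2 equiv), LiCl (4 equiv), Me3SiCl (3 equiv), THF, −78 °C; then aq. AcOH, 0 °C
Reagents that add atoms: allylmagnesium bromide (7), C=CC[Mg]Br
Why: Chlorosilane-accelerated 1,4-addition of an allylcopper reagent, in which axial attack on the half-chair with the C12 furyl group pseudo-equatorial should place the allyl arm (C10, C1) anti to the furyl group and so set quaternary C9.

Step 5
Reactants: 9
Product: 10 (3R,4S,6R)-4-allyl-6-(furan-3-yl)-3,4-dimethyloxan-2-one (C8 epimer of 12)
Conditions: LiN(iPr)2, THF, −78 °C; MeI, DMPU, −78 to −40 °C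
Reagents that add atoms: iodomethane, CI
Why: Lactone enolate alkylation in which MeI should enter axially, anti to the axial allyl arm on C9, giving the C8 epimer that step 6 corrects.

Step 6
Reactants: 10
Product: 12 (3S,4S,6R)-4-allyl-6-(furan-3-yl)-3,4-dimethyloxan-2-one, via lithium enolate 11 (not isolated)
Conditions: LiN(iPr)2, THF, −78 to −30 °C; then AcOH in THF, −78 °C
Reagents that add atoms: none
Why: Epimerisation by deprotonation and kinetic protonation, in which the proton should take the same axial path anti to the allyl arm and push the C17 methyl group equatorial, cis to the arm, as C8 requires.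

Step 7
Reactants: 12; 13 (Z)-but-2-ene-1,4-diol
Product: 14 (3S,4S,6R)-6-(furan-3-yl)-4-[(2Z)-4-hydroxybut-2-en-1-yl]-3,4-dimethyloxan-2-one
Conditions: 13 (3 equiv), Ru(=CH-C6H4-2-OiPr)(SIMes)(3,6-Cl2C6H2S2) (5 mol%), THF, 22 °C
Reagents that add atoms: (Z)-but-2-ene-1,4-diol (13), OC/C=C\CO
Why: Stereoretentive Z-selective cross-metathesis that carries the Z geometry of the diol into C1=C2, run at the lactone stage because the later 1,6-diene would ring-close to a cyclopentene.

Step 8
Reactants: 14
Product: 15 (3S,4S,6R)-6-(furan-3-yl)-4-[(2Z)-4-hydroxybut-2-en-1-yl]-3,4-dimethyloxan-2-ol (anomer mixture)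
Conditions: iBu2AlH (2.3 equiv), CH2Cl2, −78 °C; aq. Rochelle salt
Reagents that add atoms: none
Why: Partial lactone reduction, which should stop at the lactol because the aluminium hemiacetal is stable at −78 °C, with one equivalent of hydride spent on the free hydroxyl and no stereocentre touched.

Step 9
Reactants: 15
Product: 16 (2Z,5S,6R)-5-[(2R)-2-(furan-3-yl)-2-hydroxyethyl]-5,6-dimethylocta-2,7-dien-1-ol
Conditions: Ph3PCH3Br, KN(SiMe3)2 (excess), THF, 0 °C to rt
Reagents that add atoms: methyltriphenylphosphonium bromide, C[P+](c1ccccc1)(c1ccccc1)c1ccccc1.[Br-]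
Why: Wittig methylenation of the open hydroxy-aldehyde tautomer brings in C6, creates the C6=C7 vinyl group and frees the C12 hydroxyl, and the low temperature should keep the α-centre C8 from enolising.

Step 10
Reactants: 16
Product: 17 (2Z,5S,6R)-5-[(2R)-2-(furan-3-yl)-2-hydroxyethyl]-5,6-dimethylocta-2,7-dienal
Conditions: TEMPO (10 mol%), PhI(OAc)2 (1.1 equiv), CH2Cl2, 0 °C to rt
Reagents that add atoms: none
Why: Oxoammonium (TEMPO) oxidation, which prefers the primary allylic alcohol over the hindered secondary carbinol and is known to preserve Z-allylic geometry.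

Step 11
Reactants: 17; 18 methyl but-2-ynoate
Product: 19 methyl (4Z,7S,8R)-2-ethenylidene-7-[(2R)-2-(furan-3-yl)-2-hydroxyethyl]-3-hydroxy-7,8-dimethyldeca-4,9-dienoate (C3 epimers)
Conditions: 18 (3 equiv), LiN(iPr)2 (3 equiv), THF, −78 °C; add 17; AcOH quench at −78 °C
Reagents that add atoms: methyl but-2-ynoate (18), CC#CC(=O)OC
Why: Aldol-type addition of the lithium ynenolate formed by γ-deprotonation of the butynoate, which reacts with aldehydes at its α-carbon (C4) and so delivers the whole C3–C4(C18)–C5–C19 allenoate unit in one step.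

Step 12
Reactants: 19; 20 (2R)-2-methylbutanoic acid
Product: 21 methyl (4Z,7S,8R)-2-ethenylidene-7-{(2R)-2-(furan-3-yl)-2-[(2R)-2-methylbutanoyloxy]ethyl}-7,8-dimethyl-3-[(2R)-2-methylbutanoyloxy]deca-4,9-dienoate (C3 epimers)
Conditions: 20 (3 equiv), DCC (3 equiv), DMAP (10 mol%), CH2Cl2, 0 °C
Reagents that add atoms: (2R)-2-methylbutanoic acid (20), CC[C@@H](C)C(=O)O
Why: Steglich esterification of both secondary alcohols with retention at C12, so that one reagent installs the C12 ester of the target and the leaving group at C3 without any protecting group.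

Step 13
Reactants: 21
Product: 23 CNP0305973.1, methyl (1E,3Z,6S,7R)-6-{(2R)-2-(furan-3-yl)-2-[(2R)-2-methylbutanoyloxy]ethyl}-6,7-dimethyl-10-methylidenecyclodeca-1,3-diene-1-carboxylate, via B-alkyl-9-BBN adduct 22 (not isolated)
Conditions: 9-BBN-H (1.2 equiv), THF, 0 °C to rt; then syringe-pump addition to Pd(dppf)Cl2 (15 mol%), AsPh3 (15 mol%), Cs2CO3 (3 equiv), DMF/THF/H2O, final 1 mM, rt to 40 °C
Reagents that add atoms: none
Why: Proposed new method: 9-BBN-H should add to the monosubstituted C6=C7 alkene with boron on C6 (22); zerovalent palladium then ionises the C3 ester in an SN2′ sense through the acceptor-substituted C4=C5 bond of the allene to give a 1,3-dien-2-yl palladium species bonded at C5, the hydroxyborate hands C6 over to palladium, and reductive elimination forms C5–C6. The closest known reaction types are the palladium-catalysed coupling of 2,3-alkadienyl carbonates and acetates with organoboron reagents to 2-substituted 1,3-dienes and the intramolecular B-alkyl Suzuki–Miyaura macrocyclisation; what is new is their union in one ring closure on a substrate whose leaving group is also allylic to C1=C2. The ten-membered carbocycle closes by reductive elimination from an eleven-membered alkyl(dienyl)palladacycle, with C19 staying exocyclic. No stereocentre is formed and both C3 epimers converge; the C3=C4 geometry (C2 cis to C5, trans to the ester) is controlled by allylic 1,3-strain in the ionising conformer, where the C2 chain turns toward the slim sp carbon C5 and not toward the ester, and only this isomer can reach C6. The step needs boron on C6 and not on the allene, ionisation toward C5 and not toward C1, and ring closure instead of oligomerisation; the electron-poor, fully substituted allenoate, the preference of zerovalent palladium for the acceptor-bearing π bond, and high dilution together with the fold set by the cis C1=C2 bond and quaternary C9 should secure these. The wide-bite-angle dppf ligand should favour reductive elimination over β-hydride loss from C7, and the mild temperature should keep the triene from sigmatropic hydrogen shifts.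

Compound list
1 | furan-3-carbaldehyde | O=Cc1ccoc1 | starting material
2 | tributyl(2-methylprop-2-en-1-yl)stannane | C=C(C)C[Sn](CCCC)(CCCC)CCCC | starting material
3 | (1R)-1-(furan-3-yl)-3-methylbut-3-en-1-ol | C=C(C)C[C@@H](O)c1ccoc1 | intermediate
4 | prop-2-enoyl chloride | C=CC(=O)Cl | starting material
5 | (1R)-1-(furan-3-yl)-3-methylbut-3-en-1-yl prop-2-enoate | C=C(C)C[C@@H](OC(=O)C=C)c1ccoc1 | intermediate
6 | (6R)-6-(furan-3-yl)-4-methyl-5,6-dihydro-2H-pyran-2-one | O=C1C=C(C)C[C@@H](O1)c2ccoc2 | intermediate
7 | allylmagnesium bromide | C=CC[Mg]Br | starting material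
8 | {[(4S,6R)-4-allyl-6-(furan-3-yl)-4-methyl-5,6-dihydro-4H-pyran-2-yl]oxy}trimethylsilane (not isolated) | C[Si](C)(C)OC1=C[C@](C)(C[C@@H](O1)c2ccoc2)CC=C | intermediate
9 | (4S,6R)-4-allyl-6-(furan-3-yl)-4-methyloxan-2-one | O=C1C[C@](C)(C[C@@H](O1)c2ccoc2)CC=C | intermediate
10 | (3R,4S,6R)-4-allyl-6-(furan-3-yl)-3,4-dimethyloxan-2-one | O=C1[C@H](C)[C@](C)(C[C@@H](O1)c2ccoc2)CC=C | intermediate
11 | lithium enolate of 10 (not isolated) | [Li+].[O-]C1=C(C)[C@](C)(C[C@@H](O1)c2ccoc2)CC=C | intermediate
12 | (3S,4S,6R)-4-allyl-6-(furan-3-yl)-3,4-dimethyloxan-2-one | O=C1[C@@H](C)[C@](C)(C[C@@H](O1)c2ccoc2)CC=C | intermediate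
13 | (Z)-but-2-ene-1,4-diol | OC/C=C\CO | starting material
14 | (3S,4S,6R)-6-(furan-3-yl)-4-[(2Z)-4-hydroxybut-2-en-1-yl]-3,4-dimethyloxan-2-one | O=C1[C@@H](C)[C@](C)(C[C@@H](O1)c2ccoc2)C/C=C\CO | intermediate
15 | (3S,4S,6R)-6-(furan-3-yl)-4-[(2Z)-4-hydroxybut-2-en-1-yl]-3,4-dimethyloxan-2-ol (anomers) | OC1[C@@H](C)[C@](C)(C[C@@H](O1)c2ccoc2)C/C=C\CO | intermediate
16 | (2Z,5S,6R)-5-[(2R)-2-(furan-3-yl)-2-hydroxyethyl]-5,6-dimethylocta-2,7-dien-1-ol | C=C[C@@H](C)[C@](C)(C[C@@H](O)c1ccoc1)C/C=C\CO | intermediate
17 | (2Z,5S,6R)-5-[(2R)-2-(furan-3-yl)-2-hydroxyethyl]-5,6-dimethylocta-2,7-dienal | C=C[C@@H](C)[C@](C)(C[C@@H](O)c1ccoc1)C/C=C\C=O | intermediate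
18 | methyl but-2-ynoate | CC#CC(=O)OC | starting material
19 | methyl (4Z,7S,8R)-2-ethenylidene-7-[(2R)-2-(furan-3-yl)-2-hydroxyethyl]-3-hydroxy-7,8-dimethyldeca-4,9-dienoate (C3 epimers) | C=C[C@@H](C)[C@](C)(C[C@@H](O)c1ccoc1)C/C=C\C(O)C(=C=C)C(=O)OC | intermediate
20 | (2R)-2-methylbutanoic acid | CC[C@@H](C)C(=O)O | starting material
21 | bis[(2R)-2-methylbutanoate] of 19 (C3 epimers) | C=C[C@@H](C)[C@](C)(C[C@@H](OC(=O)[C@H](C)CC)c1ccoc1)C/C=C\C(OC(=O)[C@H](C)CC)C(=C=C)C(=O)OC | intermediate
22 | B-alkyl-9-BBN adduct of 21, boron on C6 (not isolated) | C1CC2CCCC(C1)B2CC[C@@H](C)[C@](C)(C[C@@H](OC(=O)[C@H](C)CC)c1ccoc1)C/C=C\C(OC(=O)[C@H](C)CC)C(=C=C)C(=O)OC | intermediate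
23 | CNP0305973.1 | C=C1CC[C@@H](C)[C@](C)(C[C@@H](OC(=O)[C@H](C)CC)c2ccoc2)C/C=C\C=C/1C(=O)OC | target

Total step count: 13. Longest linear sequence: 13 steps (1 to 23).

Steps most likely to fail

Step 13 (new method).
- What may go wrong: the borane may also attack the allene. Palladium may ionise the doubly allylic ester toward C1, which would erode the Z geometry or cause 1,4-elimination. The open chain may oligomerise instead of closing.
- Fallback, from 21, in known chemistry that separates diene formation from ring closure: LiBr with Pd(OAc)2 (5 mol%) in MeCN bromopalladates the allene at divalent palladium. β-Elimination of the C3 carboxylate should then give the 2-bromo-1,3-diene F1, whose geometry can be checked and purified.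
- 9-BBN-H then adds only to the vinyl group, because the bromodienoate is deactivated, giving the B-alkyl adduct F2.
- A classical intramolecular B-alkyl Suzuki–Miyaura macrocyclisation (Pd(dppf)Cl2, AsPh3, Cs2CO3, high dilution) returns to the route at 23.

Step 4.
- What may go wrong: the allyl metal may add 1,2 to the lactone carbonyl, or may not add at all to the hindered β,β-disubstituted position.
- Fallback, from 6: a better-behaved vinyl cuprate (vinylMgBr, CuI) should add in the same anti sense to give the 4-vinyl lactone F3.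
- 9-BBN-H gives the B-alkyl adduct F4, and NaBO3 oxidises it to the primary alcohol F5.
- Dess–Martin oxidation gives the aldehyde F6, and Wittig methylenation returns to the route at 9.

Step 11.
- What may go wrong: the ynenolate may attack through its γ-carbon. The basic medium may deprotonate the Z-enal at C10, with loss of the Z geometry.
- Fallback, from 17: the base is avoided altogether by a Barbier-type allenylation with methyl 4-bromobut-2-ynoate and indium metal in aqueous THF. The allylic-type organoindium reacts through the ester-bearing carbon under neutral conditions and tolerates the free hydroxyl. This returns to the route at 19.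

Further compounds
F1 | step 13 | methyl (2Z,4Z,7S,8R)-2-(1-bromoethenyl)-7-{(2R)-2-(furan-3-yl)-2-[(2R)-2-methylbutanoyloxy]ethyl}-7,8-dimethyldeca-2,4,9-trienoate | C=C[C@@H](C)[C@](C)(C[C@@H](OC(=O)[C@H](C)CC)c1ccoc1)C/C=C\C=C(/C(Br)=C)C(=O)OC
F2 | step 13 | B-alkyl-9-BBN adduct of F1, boron on C6 | C1CC2CCCC(C1)B2CC[C@@H](C)[C@](C)(C[C@@H](OC(=O)[C@H](C)CC)c1ccoc1)C/C=C\C=C(/C(Br)=C)C(=O)OC
F3 | step 4 | 4-vinyl analogue of 9, vinyl anti to the furyl group | O=C1C[C@](C)(C[C@@H](O1)c2ccoc2)C=C
F4 | step 4 | B-alkyl-9-BBN adduct of F3 | O=C1C[C@](C)(C[C@@H](O1)c2ccoc2)CCB1C2CCCC1CCC2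
F5 | step 4 | 4-(2-hydroxyethyl) analogue of 9 | O=C1C[C@](C)(C[C@@H](O1)c2ccoc2)CCO
F6 | step 4 | 4-(2-oxoethyl) analogue of 9 | O=C1C[C@](C)(C[C@@H](O1)c2ccoc2)CC=O
F0 | step 11 | none | none
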